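Does Q in the flask still climb at 40 min, or does it turn earlier? I ask what the oak run would have to show for it to keep climbing.

| flask | J | X | remark | time |
|---|---|---|---|---|
| oak | 0.10 M | 4.2 µM | run made earlier |  |
| flask | 0.050 M | 4.2 µM |  | 40 min |

oak run (percent of the J charged)

| time / min | Q / % | J / % |
|---|---|---|
| 2.00 | 3.8 | 96.6 |
| 4.00 | 6.5 | 91.9 |
| 6.00 | 10.3 | 88.4 |
| 8.00 | 12.8 | 84.6 |

(scatter of a reading: 0.5 percentage points)

- time, not beyond 40 min, at which the flask holds most Q
- the amount of Q, in percent of the J charged, at that time
- the first time at which Q reaches 25%, in the same percent, in min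



1. At its last reading, 8.00 min, the oak run has J and Q together short of the charge by 2.60%, so I treat Q as an intermediate that drains onward into something unseen.
2. Summing the Q readings over time gives 0.540 min in fractions of the charge, and dividing the gap by this gives the drain constant 0.0481 /min, the fraction of the Q present lost per minute, a reading that carries the scatter.
3. I call the balance J's rate of fall divided by drain times Q. In this ratio of rates time drops out, and in my picture of J feeding Q and Q draining onward, Q climbs while it exceeds one and peaks where it equals one. In the oak run it stands at 3.12 at the last reading.
4. Suppose J in the flask falls first-order with the oak constant 0.0209 /min. The balance then reaches one at 30.6 min, earlier than 40 min. If J instead keeps the oak's molar rate, my reckoning brings it to zero at 26.0 min. On this reckoning Q still climbs at 40 min with J's constant at half the oak's, which puts the peak at 40.5 min. I commit to a turn between 26.0 min and 30.6 min.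
5. The forecast differs from mine: it gives 40 min (28 min to 40 min), 55% (38% to 82%) and 13 min (8.5 min to 19 min), saying “I expect Q still rising at 40 min”.
6. The flask peaks at 23.2 min with 36.3% of Q, earlier than my 26.0 min, and reaches 25% at 9.64 min; at the peak J still holds 32.7%.

    Q ⇌ G (K = 12.0, k = 0.0560 /min)
    J + X → Q + X, rate k2*[J]^2*[X]/(1 + ([J]/Kh2)^2) (17.0 mM, k = 27000 /M²/s)

7. From 20.0 min to 23.1 min the flask's J falls from 39.2% to 32.7%, which puts the balance near the peak at 1.18. In the neighbour flask, the same charge stopped at 15.0 min, J is 51.8% and Q is 32.4%; the fall of J from there to the 39.2% that the asked flask holds at 20.0 min gives a balance of 1.61, above one, and the neighbour's Q stands at its highest so far, 32.4%.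

(The runs were computed from invented constants; noise was put on by code.)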